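The route rests on disconnecting the diaryl ether at the O–C1 bond of ring A, the methoxy-bearing ring (C1 carries the ether oxygen, C2 the methoxy group, C4 and C6 the bromines). Because C4 and C6 lie para and ortho to C1, both bromines are carried as nitro groups that activate C1 for addition–elimination. In one operation the phenoxide of 2,4-dibromophenol (ring B) displaces chloride from 2-chloro-1-methoxy-3,5-dinitrobenzene, joining the two rings with every substituent position already fixed. The precursor is an aryl chloride flanked by methoxy and nitro, with a second nitro para. Iron reduction and a double Sandmeyer bromination then deliver the target.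

Key step: step 3

Remark: the target has no stereocentre; 2-methoxy-4-nitrophenol and 2,4-dibromophenol are taken as purchasable; the polynitro intermediates are energetic and the diazonium salt is never isolated.

Step 1
Reactants: 1 2-methoxy-4-nitrophenol (4-nitroguaiacol)
Product: 2 2-methoxy-4,6-dinitrophenol
Conditions: HNO3 (70%, 1.1 equiv), AcOH, 10 °C to rt
Reagents that add atoms: nitric acid, O[N+](=O)[O-]
Why: Electrophilic aromatic nitration; the hydroxyl directs to its one free ortho position, which is also meta to the nitro group already present, and that nitro group tempers oxidation of the phenol.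

Step 2
Reactants: 2 2-methoxy-4,6-dinitrophenol
Product: 4 2-chloro-1-methoxy-3,5-dinitrobenzene, via 2-methoxy-4,6-dinitrophenyl phosphorodichloridate 3 (not isolated)
Conditions: POCl3 (excess), PhNEt2 (1.1 equiv), 90 °C; then ice-water
Reagents that add atoms: phosphorus oxychloride, O=P(Cl)(Cl)Cl
Why: Deoxychlorination of an activated phenol: O-phosphorylation makes the oxygen a dichlorophosphate leaving group, which chloride displaces by addition–elimination at the carbon ortho and para to the nitro groups, as in the conversion of 2,4-dinitrophenols into their chlorides.

Step 3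
Reactants: 4 2-chloro-1-methoxy-3,5-dinitrobenzene; 5 2,4-dibromophenol
Product: 6 1-(2,4-dibromophenoxy)-2-methoxy-4,6-dinitrobenzene
Conditions: K2CO3 (1.5 equiv), dry DMF, rt to 50 °C
Reagents that add atoms: none
Why: Carbonate deprotonates 5, and the phenoxide adds to the chlorine-bearing carbon of 4 (C1 of ring A) to give an anionic Meisenheimer adduct whose charge rests on the nitro groups at C4 and C6; loss of chloride restores aromaticity and completes the addition–elimination (SNAr). The closest known reaction type is the etherification of phenoxides with 1-chloro-2,4-dinitrobenzenes. No ring is closed and no stereocentre is created. The step needs chemoselectivity and site selectivity: C1 is the only carbon of 4 at which attack places charge on both nitro groups, the methoxy carbon is meta to both, and the C–Br bonds of 5 sit on an unactivated ring, so only chloride should be displaced. Dry solvent and mild temperature keep hydrolysis of 4, or of the activated ether 6, from competing.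

Step 4
Reactants: 6 1-(2,4-dibromophenoxy)-2-methoxy-4,6-dinitrobenzene
Product: 7 4-(2,4-dibromophenoxy)-5-methoxybenzene-1,3-diamine
Conditions: Fe powder, NH4Cl, EtOH/H2O (4:1), 80 °C; filtration through Celite under N2, used at once
Reagents that add atoms: none
Why: Béchamp-type reduction: electron transfer from zerovalent iron takes both nitro groups through the nitroso and hydroxylamine stages to the amines without inserting into aryl C–Br bonds, and the near-neutral medium leaves the activated diaryl ether intact.

Step 5
Reactants: 7 4-(2,4-dibromophenoxy)-5-methoxybenzene-1,3-diamine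
Product: 9 1,5-dibromo-2-(2,4-dibromophenoxy)-3-methoxybenzene, via 4-(2,4-dibromophenoxy)-5-methoxybenzene-1,3-bis(diazonium) bis(hydrogensulfate) 8 (not isolated)
Conditions: NaNO2, conc. H2SO4, then 7 in AcOH, 0–10 °C; urea; then added to CuBr, 48% HBr, 0 °C to 50 °C
Reagents that add atoms: hydrobromic acid, Br; copper monobromide, [Cu]Br (bromine carrier, regenerated from HBr); sodium nitrite, [Na+].[O-]N=O (outer nitrogens of 8 only, lost as N2); sulfuric acid, OS(=O)(=O)O (counter-ions of 8 only)
Why: Double Sandmeyer reaction: nitrosylsulfuric acid keeps both amino groups protonated until each is diazotised, which suppresses azo coupling of the electron-rich meta-diamine, and monovalent copper then reduces each diazonium group to an aryl radical that takes bromine from a divalent copper bromide species with loss of N2.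

Compound list
1 | 2-methoxy-4-nitrophenol | COc1cc([N+](=O)[O-])ccc1O | starting material
2 | 2-methoxy-4,6-dinitrophenol | COc1cc([N+](=O)[O-])cc([N+](=O)[O-])c1O | intermediate
3 | 2-methoxy-4,6-dinitrophenyl phosphorodichloridate | COc1cc([N+](=O)[O-])cc([N+](=O)[O-])c1OP(=O)(Cl)Cl | intermediate
4 | 2-chloro-1-methoxy-3,5-dinitrobenzene | COc1cc([N+](=O)[O-])cc([N+](=O)[O-])c1Cl | intermediate
5 | 2,4-dibromophenol | Oc1ccc(Br)cc1Br | starting material
6 | 1-(2,4-dibromophenoxy)-2-methoxy-4,6-dinitrobenzene | COc1cc([N+](=O)[O-])cc([N+](=O)[O-])c1Oc1ccc(Br)cc1Br | intermediate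
7 | 4-(2,4-dibromophenoxy)-5-methoxybenzene-1,3-diamine | COc1cc(N)cc(N)c1Oc1ccc(Br)cc1Br | intermediate
8 | 4-(2,4-dibromophenoxy)-5-methoxybenzene-1,3-bis(diazonium) bis(hydrogensulfate) | COc1cc([N+]#N)cc([N+]#N)c1Oc1ccc(Br)cc1Br.OS(=O)(=O)[O-].OS(=O)(=O)[O-] | intermediate
9 | 1,5-dibromo-2-(2,4-dibromophenoxy)-3-methoxybenzene | COc1cc(Br)cc(Br)c1Oc1ccc(Br)cc1Br | target

Total step count: 5. Longest linear sequence: 5 steps (1 to 9); 2,4-dibromophenol 5 enters at step 3.

Steps most likely to fail

Step 5. Three processes threaten it:
- diazonium groups may couple with amine that is not yet diazotised, giving azo or triazene material;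
- water or bromide may attack C1 and expel the aryloxy group while two diazonium groups activate that carbon;
- the aryl radical at C6 may cyclise onto ring B in a Pschorr-type closure.

The fallback introduces the bromines one at a time, so that only one diazonium group is ever present, and always on a ring that no longer carries a free amine. It sets out from 6. Partial reduction with SnCl2·2H2O (about 3 equiv, EtOH, rt) should give 2-(2,4-dibromophenoxy)-3-methoxy-5-nitroaniline F1. F1 is drawn with the C6 nitro group reduced, the usual outcome with SnCl2 for a nitro group ortho to an ether oxygen; the order in which the two nitro groups are converted does not affect the final product. Diazotisation (NaNO2, H2SO4/AcOH, 0 °C) gives 2-(2,4-dibromophenoxy)-3-methoxy-5-nitrobenzenediazonium hydrogensulfate F2, which CuBr in 48% HBr converts into 1-bromo-2-(2,4-dibromophenoxy)-3-methoxy-5-nitrobenzene F3. Reduction with Fe powder and NH4Cl gives 3-bromo-4-(2,4-dibromophenoxy)-5-methoxyaniline F4. Its diazonium salt, 3-bromo-4-(2,4-dibromophenoxy)-5-methoxybenzenediazonium hydrogensulfate F5, is brominated with CuBr and HBr, and the fallback comes back to the route at 9.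

Step 2. The reaction may stall at the phosphate ester, which reverts to the phenol on quenching, or the activated chloride may hydrolyse during aqueous work-up. The fallback separates activation from displacement. It sets out from 2, which is sulfonylated (TsCl, Et3N, CH2Cl2, 0 °C) to the isolable 2-methoxy-4,6-dinitrophenyl 4-methylbenzenesulfonate F6. Chloride then displaces the sulfonate at the aryl carbon (LiCl, DMF, 60–80 °C) with non-aqueous isolation, and the fallback comes back to the route at 4.

Step 3. Addition at C1, which is flanked by methoxy and nitro, may be slow enough for hydrolysis by adventitious water, or base-mediated cleavage of the product ether, to compete. The fallback changes the electrophile. It sets out from 4, which undergoes halogen exchange (spray-dried KF, 18-crown-6, MeCN, 80 °C) to 2-fluoro-1-methoxy-3,5-dinitrobenzene F7. Addition to the fluoride is much faster, so it should couple with 5 (K2CO3, MeCN, rt) under conditions too mild for the side processes, and the fallback comes back to the route at 6.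

Further compounds
F1 | step 5 | 2-(2,4-dibromophenoxy)-3-methoxy-5-nitroaniline | COc1cc([N+](=O)[O-])cc(N)c1Oc1ccc(Br)cc1Br
F2 | step 5 | 2-(2,4-dibromophenoxy)-3-methoxy-5-nitrobenzenediazonium hydrogensulfate | COc1cc([N+](=O)[O-])cc([N+]#N)c1Oc1ccc(Br)cc1Br.OS(=O)(=O)[O-]
F3 | step 5 | 1-bromo-2-(2,4-dibromophenoxy)-3-methoxy-5-nitrobenzene | COc1cc([N+](=O)[O-])cc(Br)c1Oc1ccc(Br)cc1Br
F4 | step 5 | 3-bromo-4-(2,4-dibromophenoxy)-5-methoxyaniline | COc1cc(N)cc(Br)c1Oc1ccc(Br)cc1Br
F5 | step 5 | 3-bromo-4-(2,4-dibromophenoxy)-5-methoxybenzenediazonium hydrogensulfate | COc1cc([N+]#N)cc(Br)c1Oc1ccc(Br)cc1Br.OS(=O)(=O)[O-]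
F6 | step 2 | 2-methoxy-4,6-dinitrophenyl 4-methylbenzenesulfonate | COc1cc([N+](=O)[O-])cc([N+](=O)[O-])c1OS(=O)(=O)c1ccc(C)cc1
F7 | step 3 | 2-fluoro-1-methoxy-3,5-dinitrobenzene | COc1cc([N+](=O)[O-])cc([N+](=O)[O-])c1F
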